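Early in the theta run product grows evenly, 10.9% at 2.50 min and 21.4% at 5.00 min, but the later readings of every run bend away from such a line. The ledger follows substrate, the limiting reagent. The first entry is the product read. The second entry, found by subtraction, is the part of the charge not yet product, in whatever form it stands.

| setting | alpha | epsilon | theta | south | north | east | north-east | south-east | north-west |
|---|---|---|---|---|---|---|---|---|---|
| substrate | 0.27 M | 1.3 M | 2 M | 2.0 M | 2.0 M | 1.2 M | 2.0 M | 2.0 M | 0.50 M |
| free catalyst | 160 mM | 160 mM | 73 mM | 160 mM | 160 mM | 40 mM | 100 mM | 160 mM | 40 mM |
| temperature | 65 °C | 98 °C | 65 °C | 100 °C | 70 °C | 110 °C | 50 °C | 110 °C | 70 °C |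
| remark | run made earlier | run made earlier | run made earlier |  |  |  |  |  |  |
| time |  |  |  | 12 min | 12 min | 12 min | 12 min | 12 min | 12 min |

- alpha (time / min: product / %): 0.833: 10.4; 2.50: 32.0; 4.00: 44.3; 6.00: 56.1; 10.0: 68.5; 12.0: 71.4
- epsilon (time / min: product / %): 0.500: 32.8; 1.00: 48.4; 1.50: 55.7; 2.00: 60.9; 2.50: 62.9; 3.00: 65.1
- theta (time / min: product / %): 2.50: 10.9; 5.00: 21.4; 8.00: 32.5; 10.0: 38.2; 12.0: 43.1

(scatter of a reading: 0.5 percentage points)

- the analysis behind the earlier runs scatters by 0.5 percentage points, standard deviation

- the flasks put in order of amount of product, in percent of the substrate charged, best first, at 12 min (south / north / east / north-east / south-east / north-west)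
- the same order at 2.5 min (south / north / east / north-east / south-east / north-west)
- the amount of product, in percent of the substrate charged of the flask you put first, at 12 min
- the amount of product, in percent of the substrate charged of the flask you put last, at 12 min

The books at the last readings are these. The alpha run holds 71.4% as product and 28.6% not yet product. The theta run holds 43.1% and 56.9%. Counted as turnovers per catalyst charged, alpha made 1.20 and theta 11.8, at one temperature and one time. The raw count follows the substrate charge, so it describes no property of the catalyst.

A better entry is the reach: the natural logarithm of the charge over the part not yet product, divided by the catalyst charged. Theta gives 7.72 M⁻¹ and alpha 7.82 M⁻¹, nearly equal despite very different charges.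

The epsilon run has almost stopped: its last interval adds 2.2 percentage points, with 34.9% not yet product. The near-equal reach of alpha and theta ties conversion to the catalyst charged. This reckoning therefore reads the stop as a dying catalyst, and then epsilon's reach of 6.58 M⁻¹, lower than the cold one, is what a hot charge buys in its whole life.

Hot flasks then end near a fixed reach: south at 65.1% and east, with its thin charge, at 23.1%. South-east should fall below south. The cold reach gives north 70.9% and north-west 26.6%. North-east, colder than the theta run, goes last. This reckoning differs from the forecast mainly at east.

The forecast, holding that “The runs fit a reversible approach to equilibrium”, gave north > south > south-east > east > north-west > north-east at 12 min and south > south-east > east > north > north-west > north-east at 2.5 min, with 69.5% for the first flask and 26% for the last.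

The flasks give north > south > south-east > north-west > east > north-east at 12 min and south > south-east > north > east > north-west > north-east at 2.5 min, with north at 75.3%, north-east at 18.6%, east at 23.4% and north-west at 39.3%.

    catalyst intermediate → free catalyst + product (k = 0.150 s⁻¹, Ea = 87.0 kJ mol⁻¹)
    substrate + free catalyst → catalyst intermediate (k = 0.0300 M⁻¹ s⁻¹, Ea = 55.0 kJ mol⁻¹)
    free catalyst → spent catalyst B (k = 9.20 × 10⁻⁴ s⁻¹, Ea = 96.0 kJ mol⁻¹)
    2 catalyst intermediate ⇌ resting dimer, settled at all times (K = 26.0 M⁻¹, ΔH = −11.0 kJ mol⁻¹)
    2 free catalyst → spent catalyst A (k = 0.0110 M⁻¹ s⁻¹, Ea = 54.0 kJ mol⁻¹)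
    (constants at 70 °C)

North's result of 75.3% stands above its reckoned figure, and the loss of two free catalyst to spent catalyst A, acting together with the length of the run, is part of what holds north there: without that step north gives 87.1%, and at 120 min north gives 91.3%. On a second flask, like north but with 0.040 M of free catalyst, the reach gives 26.6%. The simulated flask gives 35.0% at 12.0 min.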